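Atom numbering used throughout: C1 is the ring carbon bearing C7H2OBz, C2 the vinylic CH, C3 to C6 the four carbinol carbons (benzoate on O5).

## Analysis of the target

Target 17 is a monocyclic cyclohexene: C1=C2 is a trisubstituted alkene, C1 carries the exocyclic C7H2 benzoate, and C3 to C6 are four contiguous carbinol carbons with a second benzoate on O5 and free hydroxyls on O3, O4 and O6. The configuration is 3R,4S,5R,6S, which places O3/O4 trans, O4/O5 cis and O5/O6 trans, so O4/O5 is the only cis-diol and the two allylic oxygens O3 and O6 share the face opposite to it. The O5 benzoate lies between two free hydroxyls and can migrate under base, the C3–O, C6–O and C7–O bonds are all allylic, and the alkene together with the allylic ester rules out late hydrogenolysis. The difficulty is twofold: four contiguous oxygenated stereocentres on a ring that has no carbon substituent to steer them, and acylation of exactly two of five oxygens, the primary O7 and the internal secondary O5. The plan rests on two features: C3, C4 and C5 have the configuration of C2, C3 and C4 of D-arabinose (threo, then erythro), and C7–C1=C2 is an acrylate unit whose α-carbon C1 is bonded to the carbinol C6, the pattern that a Morita–Baylis–Hillman reaction leaves behind. Cutting C1–C6 therefore opens the ring to a linear seven-carbon enoate aldehyde in which every carbon and three of the four stereocentres come from the pentose and a two-carbon ylide.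

## Retrosynthetic reasoning

C5–O acyl bond, from 17 back to 14 and 15. The internal benzoate is removed first in the backward sense because it is the group most prone to migrate and should be installed last. O4/O5 is the only cis-diol of tetraol 14, so orthoester 15 should engage it selectively as the cyclic orthobenzoate 16. Acidic opening of such cis-fused orthoesters leaves the acyl group on the axial oxygen. In the half-chair that keeps O6 pseudo-axial, away from the C7 substituent on C1, O5 is axial and O4 equatorial. A tin-mediated acylation would favour the equatorial oxygen and was not considered.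

O7 acyl bond, protecting groups and C7 oxidation state, from 14 back to 13, then to 11 and 12, then to 10. Tetraol 14 comes from 13 by one acidic operation that removes both the acetal and the silyl ether. The C7 benzoate of 13 is cut back to diol 11 and acid chloride 12, because the primary allylic hydroxyl should be acylated ahead of the hindered secondary C6 hydroxyl. Diol 11 is the reduction product of ester 10, so C7 enters at the ester level and is adjusted after the ring is made.

C1–C6 bond, from 10 back to 9, the key disconnection. A carbinol next to the α-carbon of an enoate is the retron of a Morita–Baylis–Hillman reaction. Cutting here, rather than at C2–C3 or across the alkene, gives the open-chain enoate aldehyde 9, in which the full carbon count and the C3, C4 and C5 configurations are already present. The forward step has to close a six-membered ring, bring the alkene back in the endocyclic position and set C6 trans to O5.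

C1=C2 bond and the C6 aldehyde, from 9 back to 8, then to 5 and 6. Aldehyde 9 is the oxidation product of primary alcohol 8. Alcohol 8 is the olefination product of lactol 5, which reacts through its open-chain form 7 with the stabilised ylide 6. The pyranose ring oxygen becomes the primary hydroxyl that is then oxidised, so one olefination installs C1 and C7 and exposes C6.

Protecting-group pattern on the pentose, from 5 back to 4, 3, 2 and 1. Lactol 5 needs the cis-3,4-diol tied as an isopropylidene acetal (target O4/O5), O2 as a silyl ether (target O3) and a free anomeric centre. This follows from glycoside 2 of D-arabinose 1. The benzyl group masks the anomeric carbon while the cis-diol is acetalised to give 3 and O2 is silylated to give 4, and it is then removed by hydrogenolysis before any alkene is present.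

## Alternatives that were turned down

Alternative 1: Arene cis-dihydroxylation. The C4–O and C5–O bonds are traced back to an aromatic ring. Whole-cell oxidation of bromobenzene A2 by a bacterial arene dioxygenase would add dioxygen across one ortho,meta bond of A2 and give (1S,2S)-3-bromocyclohexa-3,5-diene-1,2-diol A1 as a single enantiomer. Mapped onto 17, the cis-diol of A1 is O4/O5 and its bromine sits on C6. In its favour, the ring and the absolute configuration come from one step starting from the cheap arene A2, the 4,5-cis relationship is exact, and the diene termini C3 and C6 of A1 are where the remaining oxygens are needed, both anti to a protected diol. Against it, the halogen that A2 passes on to A1 is on C6, which must become a carbinol, and not on C1, where C7 has to be attached. C7 would therefore have to be joined to an internal sp2 carbon by a separate C–C bond formation after C6 has been turned into a ketone. That ketone would then have to be reduced from the face shielded by the cis-fused diol protecting group to reach the 5,6-trans alcohol. In comparison, A1 is stronger in that no carbocyclisation is at risk and the enantiopurity is enzymatic. The chosen route offers in its place all seven carbons at the right oxidation level from one olefination and only one stereocentre to create.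

Alternative 2: Ketoaldehyde aldol from a 6-deoxyhexose. The C2–C3 bond is cut. The methyl ketone of 2,3,4-tri-O-benzyl-6-deoxy-L-lyxo-hexos-5-ulose A4, which would be prepared from L-rhamnose A5, adds as its enamine or enolate to the aldehyde carbon of A4. This aldol closure gives 2,3,4-tris(benzyloxy)-5-hydroxycyclohexanone A3, in which the sugar methyl group has become C2 and the ketone is C1. In its favour, A5 is cheap, the three stereocentres of A4 map correctly onto C4, C5 and C6, and a six-membered aldol closure of a 1,5-ketoaldehyde such as A4 is more dependable than a Baylis–Hillman closure of an enoate. Against it, A3 lacks C7 and the alkene. A one-carbon unit must be added at the C1 carbonyl and the C1=C2 alkene introduced regioselectively, while the β-hydroxy ketone of A3 is prone to dehydrate across C2–C3 and to epimerise at C6. The three benzyl ethers are equivalent and cannot be hydrogenolysed once the alkene and the allylic benzoate are present, and C3 must still be set trans to O4. In comparison, this alternative is stronger on the reliability of the ring closure. The chosen route delivers ring, C7 and alkene in the same step and carries protecting groups that fall in one acidic operation.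

Alternative 3: [4+2] Photooxygenation of a shikimate-derived diene. The C3–O and C6–O bonds are cut together. Methyl (3R,4S)-3,4-(isopropylidenedioxy)cyclohexa-1,5-diene-1-carboxylate A7, available from shikimic acid A8, would undergo dye-sensitised [4+2] photooxygenation across C3 and C6 on the face anti to the acetal. The product would be the bicyclic endoperoxide A6, an acetonide-fused 2,3-dioxabicyclo[2.2.2]oct-5-ene methyl ester, and reduction of its O–O bond would give the 3,6-diol with the configuration of 17. In its favour, A8 already contains C7, the C1=C2 alkene and the cis-diol in the correct absolute sense, both allylic oxygens arrive in one substrate-controlled step, and the route would be two or three steps shorter than the one chosen. On step economy this alternative is the stronger. Against it, A7 is an ester-deactivated diene and should react slowly with an electrophilic oxidant, ene pathways at the allylic acetal C–H bonds compete, and A7 aromatises easily by loss of an acetal oxygen. A6 has an acidic C3–H (γ to the ester), so base-induced fragmentation to a C3 ketone threatens before reduction. In comparison, the chosen route gives in exchange three stereocentres fixed by the sugar, no photochemical or peroxide step, and differentiated allylic oxygens (O3 silylated, O6 free) from the moment the ring forms. The endgame from the reduced diol would be the same as in steps 8 to 11.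

Key step: step 7

Assumption: lactol 5 is used as the anomeric mixture and enoates 8 and 9 are drawn as the E isomers; neither point matters, because the anomeric centre is destroyed in step 5 and the alkene geometry is erased when the phosphine adds in step 7.

## Route

Step 1
Reactants: 1 D-arabinose
Product: 2 benzyl β-D-arabinopyranoside
Conditions: BnOH (solvent), HCl (g), rt; crystallisation
Reagents that add atoms: benzyl alcohol, OCc1ccccc1
Why: Fischer glycosidation under thermodynamic control gives the pyranoside with the axial (β) benzyloxy group favoured by the anomeric effect, and this anomer should crystallise from the mixture; C2 to C4 are untouched.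

Step 2
Reactants: 2 benzyl β-D-arabinopyranoside
Product: 3 benzyl 3,4-O-isopropylidene-β-D-arabinopyranoside
Conditions: Me2C(OMe)2, TsOH·H2O (cat.), acetone, rt; Et3N quench
Reagents that add atoms: 2,2-dimethoxypropane, COC(C)(C)OC
Why: Acid-catalysed transacetalisation; only the cis-3,4-diol can form a strain-free five-membered isopropylidene acetal, which leaves O2 free.

Step 3
Reactants: 3 benzyl 3,4-O-isopropylidene-β-D-arabinopyranoside
Product: 4 benzyl 2-O-(tert-butyldimethylsilyl)-3,4-O-isopropylidene-β-D-arabinopyranoside
Conditions: TBSOTf, 2,6-lutidine, CH2Cl2, 0 °C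
Reagents that add atoms: tert-butyldimethylsilyl trifluoromethanesulfonate, CC(C)(C)[Si](C)(C)OS(=O)(=O)C(F)(F)F
Why: Silylation of the single remaining hydroxyl; the triflate is used because O2 is flanked by the axial anomeric substituent and the acetal, and the buffered conditions leave acetal and glycoside intact.

Step 4
Reactants: 4 benzyl 2-O-(tert-butyldimethylsilyl)-3,4-O-isopropylidene-β-D-arabinopyranoside
Product: 5 2-O-(tert-butyldimethylsilyl)-3,4-O-isopropylidene-D-arabinopyranose (anomeric mixture)
Conditions: H2 (1 atm), Pd/C, EtOAc, rt
Reagents that add atoms: none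
Why: Hydrogenolysis of the anomeric benzyl ether under neutral conditions frees the lactol; silyl ether and acetal are inert, and no alkene is yet present.

Step 5
Reactants: 5 2-O-(tert-butyldimethylsilyl)-3,4-O-isopropylidene-D-arabinopyranose; 6 methyl (triphenylphosphoranylidene)acetate
Product: 8 methyl (2E,4R,5R,6R)-4-(tert-butyldimethylsilyloxy)-7-hydroxy-5,6-(isopropylidenedioxy)hept-2-enoate, via open-chain hydroxy aldehyde 7 (not isolated)
Conditions: Ph3P=CHCO2Me, PhCO2H (cat.), toluene, 80 °C
Reagents that add atoms: methyl (triphenylphosphoranylidene)acetate (6), COC(=O)C=P(c1ccccc1)(c1ccccc1)c1ccccc1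
Why: Wittig olefination of the lactol through its aldehyde tautomer 7; the stabilised ylide in an aprotic solvent should favour the E-enoate, and the near-neutral medium should keep the freed primary hydroxyl from adding back to the enoate. No stereocentre is made or touched.

Step 6
Reactants: 8 methyl (2E,4R,5R,6R)-4-(tert-butyldimethylsilyloxy)-7-hydroxy-5,6-(isopropylidenedioxy)hept-2-enoate
Product: 9 methyl (2E,4R,5R,6S)-4-(tert-butyldimethylsilyloxy)-5,6-(isopropylidenedioxy)-7-oxohept-2-enoate
Conditions: Dess–Martin periodinane, NaHCO3, CH2Cl2, 0 °C → rt; used crude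
Reagents that add atoms: none
Why: Buffered Dess–Martin oxidation of the primary alcohol; base-free conditions should preserve the epimerisable α-alkoxy aldehyde on the cis-dioxolane and avoid oxa-Michael closure.

Step 7
Reactants: 9 methyl (2E,4R,5R,6S)-4-(tert-butyldimethylsilyloxy)-5,6-(isopropylidenedioxy)-7-oxohept-2-enoate
Product: 10 methyl (3R,4R,5R,6S)-3-(tert-butyldimethylsilyloxy)-6-hydroxy-4,5-(isopropylidenedioxy)cyclohex-1-ene-1-carboxylate
Conditions: PMe3 (1.0 equiv, 1 M in THF), t-BuOH (5 equiv), THF, 0 °C → rt, Ar
Reagents that add atoms: none
Why: PMe3 adds in conjugate fashion to C2 of the enoate and forms a phosphonium ester enolate, so the alkene geometry of 9 no longer matters. The enolate carbon C1 then attacks the C6 aldehyde, and proton transfer from C1 (shuttled by t-BuOH) followed by loss of PMe3 from C2 restores the C1=C2 alkene, now inside the ring. The closest known reaction type is the phosphine-mediated intramolecular Morita–Baylis–Hillman cyclisation of ω-formyl α,β-unsaturated esters and thioesters to cyclohexenols. The ring closes in the 6-(enolexo)-exo-trig mode, and the cis-dioxolane holds the C3 and C6 arms on the same side, which preorganises the reacting ends. C6 is the only new stereocentre and is controlled by C5: in the half-chair transition state with the C3 silyloxy group pseudo-equatorial, the carbonyl oxygen lies anti to the C5–O bond (dipole-minimised, Cornforth-type), which puts the alkoxide on the convex face of the cis-fused bicycle and gives the 5,6-trans (6S) alcohol. Because the aldol addition is reversible and the elimination is slower, the product ratio should reflect this lower-energy trans alkoxide. The step also needs C–C bond formation to outrun epimerisation at C5 and β-elimination of the acetal oxygen, which the weakly basic neutral phosphine and the poor orbital alignment for ring-opening elimination within the dioxolane should secure. C3, C4 and C5 are not touched.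

Step 8
Reactants: 10 methyl (3R,4R,5R,6S)-3-(tert-butyldimethylsilyloxy)-6-hydroxy-4,5-(isopropylidenedioxy)cyclohex-1-ene-1-carboxylate
Product: 11 [(3R,4R,5R,6S)-3-(tert-butyldimethylsilyloxy)-6-hydroxy-4,5-(isopropylidenedioxy)cyclohex-1-en-1-yl]methanol
Conditions: i-Bu2AlH (3.5 equiv), CH2Cl2, −78 → −20 °C; aq. potassium sodium tartrate (KNaC4H4O6)
Reagents that add atoms: none
Why: 1,2-Reduction of the conjugated ester to the allylic alcohol by i-Bu2AlH; the excess covers the free C6 hydroxyl, and silyl ether and acetal survive at low temperature.

Step 9
Reactants: 11 [(3R,4R,5R,6S)-3-(tert-butyldimethylsilyloxy)-6-hydroxy-4,5-(isopropylidenedioxy)cyclohex-1-en-1-yl]methanol; 12 benzoyl chloride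
Product: 13 [(3R,4R,5R,6S)-3-(tert-butyldimethylsilyloxy)-6-hydroxy-4,5-(isopropylidenedioxy)cyclohex-1-en-1-yl]methyl benzoate
Conditions: BzCl (1.05 equiv), 2,4,6-collidine, CH2Cl2, −78 → −40 °C
Reagents that add atoms: benzoyl chloride (12), O=C(Cl)c1ccccc1
Why: Kinetic acylation of the primary allylic hydroxyl; the secondary C6 hydroxyl is flanked by the fully substituted C1 and the dioxolane carbon C5 and should react much more slowly with a hindered, non-nucleophilic base at low temperature.

Step 10
Reactants: 13 [(3R,4R,5R,6S)-3-(tert-butyldimethylsilyloxy)-6-hydroxy-4,5-(isopropylidenedioxy)cyclohex-1-en-1-yl]methyl benzoate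
Product: 14 [(3R,4S,5R,6S)-3,4,5,6-tetrahydroxycyclohex-1-en-1-yl]methyl benzoate
Conditions: TFA/H2O/THF (2:1:1), 0 °C → rt; toluene co-evaporation
Reagents that add atoms: none
Why: Aqueous acid hydrolyses the isopropylidene acetal and the secondary silyl ether in one operation; the benzoate is stable to these conditions and the acidic medium disfavours acyl migration from O7 to O6.

Step 11
Reactants: 14 [(3R,4S,5R,6S)-3,4,5,6-tetrahydroxycyclohex-1-en-1-yl]methyl benzoate; 15 trimethyl orthobenzoate
Product: 17 [(3R,4S,5R,6S)-5-(benzoyloxy)-3,4,6-trihydroxycyclohex-1-en-1-yl]methyl benzoate, via cyclic 4,5-orthobenzoate 16 (not isolated)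
Conditions: PhC(OMe)3 (1.3 equiv), CSA (cat.), MeCN, rt; then 80% aq. AcOH, rt
Reagents that add atoms: trimethyl orthobenzoate (15), COC(OC)(OC)c1ccccc1; water, O
Why: Under acid equilibration the only cis-diol (O4/O5) should form the five-membered cyclic orthoester 16. Hydrolysis through the 2-phenyl-1,3-dioxolan-2-ylium ion and its hemiorthoester cleaves the bond to the equatorial oxygen (regioselective orthoester opening), which leaves the benzoate on the axial O5. O5 is axial because O6 prefers the pseudo-axial position that avoids A(1,2) strain with the C7 substituent, and the acidic finish avoids acyl migration.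

## Compound list

1 | D-arabinose | O=C[C@@H](O)[C@H](O)[C@H](O)CO | starting material
2 | benzyl β-D-arabinopyranoside | O(Cc1ccccc1)[C@H]2[C@@H](O)[C@H](O)[C@H](O)CO2 | intermediate
3 | benzyl 3,4-O-isopropylidene-β-D-arabinopyranoside | O(Cc1ccccc1)[C@H]2[C@@H](O)[C@@H]3OC(C)(C)O[C@@H]3CO2 | intermediate
4 | benzyl 2-O-(tert-butyldimethylsilyl)-3,4-O-isopropylidene-β-D-arabinopyranoside | O(Cc1ccccc1)[C@H]2[C@@H](O[Si](C)(C)C(C)(C)C)[C@@H]3OC(C)(C)O[C@@H]3CO2 | intermediate
5 | 2-O-(tert-butyldimethylsilyl)-3,4-O-isopropylidene-D-arabinopyranose (anomeric mixture) | OC1[C@@H](O[Si](C)(C)C(C)(C)C)[C@@H]2OC(C)(C)O[C@@H]2CO1 | intermediate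
6 | methyl (triphenylphosphoranylidene)acetate | COC(=O)C=P(c1ccccc1)(c1ccccc1)c1ccccc1 | starting material
7 | 2-O-(tert-butyldimethylsilyl)-3,4-O-isopropylidene-aldehydo-D-arabinose (open-chain tautomer of 5) | O=C[C@@H](O[Si](C)(C)C(C)(C)C)[C@@H]1OC(C)(C)O[C@@H]1CO | intermediate
8 | methyl (2E,4R,5R,6R)-4-(tert-butyldimethylsilyloxy)-7-hydroxy-5,6-(isopropylidenedioxy)hept-2-enoate | COC(=O)/C=C/[C@@H](O[Si](C)(C)C(C)(C)C)[C@@H]1OC(C)(C)O[C@@H]1CO | intermediate
9 | methyl (2E,4R,5R,6S)-4-(tert-butyldimethylsilyloxy)-5,6-(isopropylidenedioxy)-7-oxohept-2-enoate | COC(=O)/C=C/[C@@H](O[Si](C)(C)C(C)(C)C)[C@@H]1OC(C)(C)O[C@@H]1C=O | intermediate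
10 | methyl (3R,4R,5R,6S)-3-(tert-butyldimethylsilyloxy)-6-hydroxy-4,5-(isopropylidenedioxy)cyclohex-1-ene-1-carboxylate | COC(=O)C1=C[C@@H](O[Si](C)(C)C(C)(C)C)[C@@H]2OC(C)(C)O[C@@H]2[C@H]1O | intermediate
11 | [(3R,4R,5R,6S)-3-(tert-butyldimethylsilyloxy)-6-hydroxy-4,5-(isopropylidenedioxy)cyclohex-1-en-1-yl]methanol | OCC1=C[C@@H](O[Si](C)(C)C(C)(C)C)[C@@H]2OC(C)(C)O[C@@H]2[C@H]1O | intermediate
12 | benzoyl chloride | O=C(Cl)c1ccccc1 | starting material
13 | [(3R,4R,5R,6S)-3-(tert-butyldimethylsilyloxy)-6-hydroxy-4,5-(isopropylidenedioxy)cyclohex-1-en-1-yl]methyl benzoate | O=C(OCC1=C[C@@H](O[Si](C)(C)C(C)(C)C)[C@@H]2OC(C)(C)O[C@@H]2[C@H]1O)c1ccccc1 | intermediate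
14 | [(3R,4S,5R,6S)-3,4,5,6-tetrahydroxycyclohex-1-en-1-yl]methyl benzoate | O=C(OCC1=C[C@@H](O)[C@H](O)[C@H](O)[C@H]1O)c1ccccc1 | intermediate
15 | trimethyl orthobenzoate | COC(OC)(OC)c1ccccc1 | starting material
16 | cyclic 4,5-(methyl orthobenzoate) of 14 (2-methoxy-2-phenyl-1,3-dioxolane cis-fused at C4/C5; orthoester carbon as a mixture) | O=C(OCC1=C[C@@H](O)[C@@H]2OC(OC)(c3ccccc3)O[C@@H]2[C@H]1O)c1ccccc1 | intermediate
17 | [(3R,4S,5R,6S)-5-(benzoyloxy)-3,4,6-trihydroxycyclohex-1-en-1-yl]methyl benzoate | O=C(OCC1=C[C@@H](O)[C@H](O)[C@H](OC(=O)c2ccccc2)[C@H]1O)c1ccccc1 | target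

## Step count and least certain steps

Total step count: 11. Longest linear sequence: 11 steps from 1.

Step 7 (key step). What may go wrong: slow turnover, because an oxoester enoate is a weak acceptor for the phosphine and the proton-transfer and elimination stage is sluggish; during a long reaction time the α-alkoxy aldehyde can epimerise at C5. Facial selectivity at C6 may also be incomplete. The fallback sets out from 9 and comes back at 10. Lithium benzenethiolate (PhSLi, THF, −78 → −20 °C) adds to the enoate and generates the ester enolate stoichiometrically, which closes onto the aldehyde to give the β-phenylsulfanyl aldol adduct F1. Oxidation with mCPBA at −78 °C gives the sulfoxide F2. Thermal syn-elimination toward the acidic C1–H (toluene, 80 °C) then returns to 10. Should either closure deliver the 5,6-cis alcohol, the C6 epimer of 10 F3, Mitsunobu reaction with 4-nitrobenzoic acid (PPh3, DIAD, THF) from the open convex face gives the inverted 4-nitrobenzoate of 10 F4, and K2CO3 in MeOH releases 10.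

Step 5. What may go wrong: slow olefination of a hindered lactol that is mostly in its closed form, and conjugate addition of the freed primary hydroxyl to the new enoate (tetrahydropyran formation) on prolonged heating with the basic ylide. The fallback sets out from 5 and comes back at 8. Methylenation with Ph3P=CH2 (Ph3PCH3Br, KN(SiMe3)2, THF) gives the terminal alkene alcohol F5, which has no Michael acceptor. Cross-metathesis with methyl acrylate (second-generation Hoveyda–Grubbs catalyst, CH2Cl2, 40 °C) under neutral conditions then gives 8.

Step 9. What may go wrong: incomplete discrimination between the primary and the secondary allylic hydroxyl, leading to over-acylation or to acyl transfer from O7 to O6. The fallback sets out from 10 and comes back at 14. The C6 hydroxyl is capped first (TESOTf, 2,6-lutidine) as the 6-O-triethylsilyl ether of 10 F6. Reduction with i-Bu2AlH gives the 6-O-triethylsilyl ether of 11 F7, and benzoylation with 12 (pyridine, DMAP) gives the 6-O-triethylsilyl ether of 13 F8. Under the conditions of step 10 all three protecting groups fall, which gives 14.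

Step 11. What may go wrong: orthoester formation at the free C3 or C6 hydroxyl, opening of the cyclic orthoester toward O4 if the half-chair is not biased enough, and acyl migration between O5 and O4 on work-up. The fallback sets out from 13 and comes back at 17. The acetal is removed by thioacetal exchange with the silyl ether kept (EtSH, Zn(OTf)2, NaHCO3, CH2Cl2, 0 °C → rt) to give the 3-O-silyl triol F9. Its bulky C3 silyloxy group anchors the half-chair with O3 pseudo-equatorial and O5 axial. Orthoester formation with 15 (CSA, MeCN) gives the cyclic 4,5-orthobenzoate of F9 F10, and aqueous AcOH opens it to the 3-O-silyl ether of 17 F11. HF·pyridine in THF/pyridine at 0 °C removes the silyl group without base and gives 17.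

## Further compounds

F1 | step 7 | methyl 3-(tert-butyldimethylsilyloxy)-6-hydroxy-4,5-(isopropylidenedioxy)-2-(phenylsulfanyl)cyclohexane-1-carboxylate (C3 to C6 as in 10; C1 and C2 as formed) | COC(=O)C1C(Sc2ccccc2)[C@@H](O[Si](C)(C)C(C)(C)C)[C@@H]3OC(C)(C)O[C@@H]3[C@H]1O
F2 | step 7 | methyl 3-(tert-butyldimethylsilyloxy)-6-hydroxy-4,5-(isopropylidenedioxy)-2-(phenylsulfinyl)cyclohexane-1-carboxylate (sulfoxide of F1) | COC(=O)C1C(S(=O)c2ccccc2)[C@@H](O[Si](C)(C)C(C)(C)C)[C@@H]3OC(C)(C)O[C@@H]3[C@H]1O
F3 | step 7 | methyl (3R,4R,5R,6R)-3-(tert-butyldimethylsilyloxy)-6-hydroxy-4,5-(isopropylidenedioxy)cyclohex-1-ene-1-carboxylate (C6 epimer of 10) | COC(=O)C1=C[C@@H](O[Si](C)(C)C(C)(C)C)[C@@H]2OC(C)(C)O[C@@H]2[C@@H]1O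
F4 | step 7 | methyl (3R,4R,5R,6S)-3-(tert-butyldimethylsilyloxy)-4,5-(isopropylidenedioxy)-6-(4-nitrobenzoyloxy)cyclohex-1-ene-1-carboxylate (4-nitrobenzoate of 10) | COC(=O)C1=C[C@@H](O[Si](C)(C)C(C)(C)C)[C@@H]2OC(C)(C)O[C@@H]2[C@H]1OC(=O)c1ccc(cc1)[N+](=O)[O-]
F5 | step 5 | [(4R,5R)-5-[(1R)-1-(tert-butyldimethylsilyloxy)prop-2-en-1-yl]-2,2-dimethyl-1,3-dioxolan-4-yl]methanol | C=C[C@@H](O[Si](C)(C)C(C)(C)C)[C@@H]1OC(C)(C)O[C@@H]1CO
F6 | step 9 | methyl 3-(tert-butyldimethylsilyloxy)-4,5-(isopropylidenedioxy)-6-(triethylsilyloxy)cyclohex-1-ene-1-carboxylate (6-O-triethylsilyl ether of 10) | COC(=O)C1=C[C@@H](O[Si](C)(C)C(C)(C)C)[C@@H]2OC(C)(C)O[C@@H]2[C@H]1O[Si](CC)(CC)CC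
F7 | step 9 | [3-(tert-butyldimethylsilyloxy)-4,5-(isopropylidenedioxy)-6-(triethylsilyloxy)cyclohex-1-en-1-yl]methanol (6-O-triethylsilyl ether of 11) | OCC1=C[C@@H](O[Si](C)(C)C(C)(C)C)[C@@H]2OC(C)(C)O[C@@H]2[C@H]1O[Si](CC)(CC)CC
F8 | step 9 | [3-(tert-butyldimethylsilyloxy)-4,5-(isopropylidenedioxy)-6-(triethylsilyloxy)cyclohex-1-en-1-yl]methyl benzoate (6-O-triethylsilyl ether of 13) | O=C(OCC1=C[C@@H](O[Si](C)(C)C(C)(C)C)[C@@H]2OC(C)(C)O[C@@H]2[C@H]1O[Si](CC)(CC)CC)c1ccccc1
F9 | step 11 | [3-(tert-butyldimethylsilyloxy)-4,5,6-trihydroxycyclohex-1-en-1-yl]methyl benzoate (configuration as in 13) | O=C(OCC1=C[C@@H](O[Si](C)(C)C(C)(C)C)[C@H](O)[C@H](O)[C@H]1O)c1ccccc1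
F10 | step 11 | cyclic 4,5-(methyl orthobenzoate) of F9 | O=C(OCC1=C[C@@H](O[Si](C)(C)C(C)(C)C)[C@@H]2OC(OC)(c3ccccc3)O[C@@H]2[C@H]1O)c1ccccc1
F11 | step 11 | [5-(benzoyloxy)-3-(tert-butyldimethylsilyloxy)-4,6-dihydroxycyclohex-1-en-1-yl]methyl benzoate (3-O-silyl ether of 17) | O=C(OCC1=C[C@@H](O[Si](C)(C)C(C)(C)C)[C@H](O)[C@H](OC(=O)c2ccccc2)[C@H]1O)c1ccccc1
A1 | alternative 1 | (1S,2S)-3-bromocyclohexa-3,5-diene-1,2-diol | BrC1=CC=C[C@H](O)[C@@H]1O
A2 | alternative 1 | bromobenzene | Brc1ccccc1
A3 | alternative 2 | 2,3,4-tris(benzyloxy)-5-hydroxycyclohexanone (configured as C3 to C6 of 17) | O=C1C[C@@H](O)[C@H](OCc2ccccc2)[C@H](OCc2ccccc2)[C@H]1OCc1ccccc1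
A4 | alternative 2 | 2,3,4-tri-O-benzyl-6-deoxy-L-lyxo-hexos-5-ulose | O=C[C@H](OCc1ccccc1)[C@H](OCc1ccccc1)[C@@H](OCc1ccccc1)C(C)=O
A5 | alternative 2 | L-rhamnose | O=C[C@H](O)[C@H](O)[C@@H](O)[C@@H](O)C
A6 | alternative 3 | methyl 7,8-(isopropylidenedioxy)-2,3-dioxabicyclo[2.2.2]oct-5-ene-5-carboxylate (C3,C6 endoperoxide, anti to the acetal) | COC(=O)C1=C[C@@H]2[C@@H]3OC(C)(C)O[C@@H]3[C@H]1OO2
A7 | alternative 3 | methyl (3R,4S)-3,4-(isopropylidenedioxy)cyclohexa-1,5-diene-1-carboxylate | COC(=O)C1=C[C@H]2OC(C)(C)O[C@H]2C=C1
A8 | alternative 3 | shikimic acid | O=C(O)C1=C[C@@H](O)[C@@H](O)[C@H](O)C1
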